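The route rests on cutting the bond between cyclopentane C-4 (the ring CH between the two CH2 groups) and the side-chain carbinol carbon C-1′ attached to C-6 of the dihydropyranone. A nickel/iridium photoredox decarboxylative sp3–sp3 coupling joins the fully built cyclopentane core, as its C-4 bromide, with a 2-deoxy-D-ribose-derived dioxolane carboxylic acid and sets C-4 and C-1′ in one operation. It exploits the threo O–C-1′–C-6–O diol: held in a 1,3-dioxolane, the C-1′ radical bonds trans to the C-6 arm, rewriting the sugar's erythro centre, while the butenolide on C-1 screens one face of C-4. The precursors are a secondary bromide with the spiro-lactol masked as methyl acetal and a cis-dioxolane acid carrying a Z-enoate.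

Key step: step 13

Assumption: lactone acid 1, the enantiomer of the widely sold (1R,4R,5R) compound and the other product of the same salt resolution of the racemate, is bought as the single enantiomer.
Assumption: the lactol carbon of the spiro-lactone equilibrates by ring–chain tautomerism of the aldehyde acid, so the five-membered pseudo-acid with the natural configuration is taken as the thermodynamic form reached in the last step.
Locants: cyclopentane C-1 carries CO2H and the butenolide (bonded through furanone C-3), C-2 is the spiro carbon, C-4 the CH with the side chain; C-1′ is the carbinol carbon and "pyranone C-6" the O-bearing CH of the dihydropyranone. The α-face is the face of the two carboxyl carbons on C-1 and C-2 (and of the side chain in the target); the β-face is the face of the butenolide and of the CH2 arm on C-2.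

Step 1
Reactants: 1 (1S,4S,5S)-3-oxo-2-oxabicyclo[2.2.1]heptane-5-carboxylic acid
Product: 2 (1R,4S,5R)-5-allyl-3-oxo-2-oxabicyclo[2.2.1]heptane-5-carboxylic acid (allyl exo)
Conditions: LiN(iPr)2 (2.3 equiv), THF, −78 → 0 °C; allyl bromide, −78 → 25 °C; aq. HCl
Reagents that add atoms: allyl bromide C=CCBr
Why: α-Alkylation of a carboxylic acid dianion: only cyclopentane C-2 can be deprotonated (the C-1 bridgehead of the lactone cannot enolise) and allyl bromide attacks the exocyclic enediolate on the exo face, away from the lactone bridge, so the allyl group ends on the β-face and the carboxyl on the α-face, the C-2 quaternary centre being set by the two centres already present.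

Step 2
Reactants: 2 (1R,4S,5R)-5-allyl-3-oxo-2-oxabicyclo[2.2.1]heptane-5-carboxylic acid
Product: 3 1-allyl-4-hydroxy-2-[(4-methoxybenzyloxy)carbonyl]cyclopentane-1-carboxylic acid (CO2H, CO2PMB and OH cis on the α-face; allyl β)
Conditions: 4-MeOC6H4CH2OH (3 equiv), NaH (2.2 equiv), THF, 0 → 25 °C; aq. HCl to pH 3
Reagents that add atoms: 4-methoxybenzyl alcohol COc1ccc(CO)cc1
Why: Transesterification (alkoxide acyl–oxygen cleavage) of the strained bridged γ-lactone frees the C-4 hydroxyl with retention and stores the C-1 carboxyl as an acid-labile PMB ester, while the hindered C-2 carboxylate is inert; no stereocentre is created and the C-1 CH centre is in any case erased in step 4.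

Step 3
Reactants: 3 1-allyl-4-hydroxy-2-[(4-methoxybenzyloxy)carbonyl]cyclopentane-1-carboxylic acid
Product: 4 4-methoxybenzyl 4-allyl-3-oxo-2-oxabicyclo[2.2.1]heptane-5-carboxylate (ester endo)
Conditions: 2,4,6-Cl3C6H2COCl, Et3N, THF, 25 °C; then DMAP, PhMe, 25 °C, high dilution
Reagents that add atoms: none
Why: Yamaguchi lactonisation: the mixed anhydride of the C-2 acid is captured by the cis C-4 hydroxyl, which moves the lactone bridge from C-1 to C-2 so that the quaternary C-2 becomes the bridgehead and C-1 the only enolisable carbon, without touching a stereocentre.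

Step 4
Reactants: 4 4-methoxybenzyl 4-allyl-3-oxo-2-oxabicyclo[2.2.1]heptane-5-carboxylate
Product: 5 4-methoxybenzyl 4-allyl-5-(2-methoxy-2-oxoethyl)-3-oxo-2-oxabicyclo[2.2.1]heptane-5-carboxylate (CH2CO2Me exo)
Conditions: LiN(iPr)2 (1.1 equiv), THF, −78 °C; BrCH2CO2Me, −78 → −20 °C
Reagents that add atoms: methyl bromoacetate COC(=O)CBr
Why: Ester enolate alkylation: the exocyclic lithium enolate at C-1 is attacked by the bromoacetate on the exo face of the 2-oxabicyclo[2.2.1]heptane, anti to the lactone bridge, which sets the second quaternary centre with the acetate arm β and the ester α, that is with both carboxyl carbons cis as in the target.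

Step 5
Reactants: 5 4-methoxybenzyl 4-allyl-5-(2-methoxy-2-oxoethyl)-3-oxo-2-oxabicyclo[2.2.1]heptane-5-carboxylate; 6 (S)-2-hexyloxirane
Product: 8 4-methoxybenzyl 4-allyl-5-[(5S)-5-hexyl-2-oxotetrahydrofuran-3-yl]-3-oxo-2-oxabicyclo[2.2.1]heptane-5-carboxylate, via hydroxy ester 7 (not isolated)
Conditions: LiN(iPr)2, THF, −78 °C; Et2AlCl; 6, −78 → 0 °C; aq. KNaC4H4O6; then PPTS (cat.), PhMe, 60 °C
Reagents that add atoms: none
Why: Epoxide opening by an aluminium ester enolate at the terminal carbon (SN2, the oxygen-bearing S centre of 6 is not touched and becomes furanone C-5) followed by acid-catalysed γ-lactonisation onto the methyl ester, the five-membered closure being preferred over attack on the hindered PMB ester; the new furanone C-3 centre forms as a mixture that step 6 removes.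

Step 6
Reactants: 8 4-methoxybenzyl 4-allyl-5-[(5S)-5-hexyl-2-oxotetrahydrofuran-3-yl]-3-oxo-2-oxabicyclo[2.2.1]heptane-5-carboxylate
Product: 10 4-methoxybenzyl 4-allyl-5-[(5S)-5-hexyl-2-oxo-2,5-dihydrofuran-3-yl]-3-oxo-2-oxabicyclo[2.2.1]heptane-5-carboxylate, via selenide 9 (not isolated)
Conditions: LiN(iPr)2, THF, −78 °C; PhSeBr, −78 °C; then 30% H2O2, pyridine, CH2Cl2, 0 → 25 °C
Reagents that add atoms: none
Why: α-Selenenylation of the lactone enolate and selenoxide syn-elimination: because the adjacent cyclopentane C-1 is quaternary the selenoxide finds β-hydrogens only at furanone C-4, so only the endocyclic butenolide can form, and the γ-centre is not exposed to base after the alkene is in place.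

Step 7
Reactants: 10 4-methoxybenzyl 4-allyl-5-[(5S)-5-hexyl-2-oxo-2,5-dihydrofuran-3-yl]-3-oxo-2-oxabicyclo[2.2.1]heptane-5-carboxylate
Product: 11 4-methoxybenzyl 5-[(5S)-5-hexyl-2-oxo-2,5-dihydrofuran-3-yl]-3-oxo-4-(2-oxoethyl)-2-oxabicyclo[2.2.1]heptane-5-carboxylate
Conditions: OsO4 (2 mol%), NaIO4 (4 equiv), 2,6-lutidine, dioxane/H2O 3:1, 25 °C
Reagents that add atoms: sodium periodate (oxygen, relayed through OsO4) [Na+].[O-][I](=O)(=O)=O
Why: Lemieux–Johnson oxidative cleavage: OsO4 dihydroxylates the electron-rich monosubstituted alkene much faster than the electron-poor trisubstituted butenolide alkene and periodate cleaves the diol to the aldehyde, no stereocentre being involved.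

Step 8
Reactants: 11 4-methoxybenzyl 5-[(5S)-5-hexyl-2-oxo-2,5-dihydrofuran-3-yl]-3-oxo-4-(2-oxoethyl)-2-oxabicyclo[2.2.1]heptane-5-carboxylate
Product: 13 4-methoxybenzyl 6-[(5S)-5-hexyl-2-oxo-2,5-dihydrofuran-3-yl]-8-hydroxy-3-methoxy-1-oxo-2-oxaspiro[4.4]nonane-6-carboxylate (OH α; acetal epimers), via hemiacetal 12 (not isolated)
Conditions: (+)-camphorsulfonic acid (10 mol%), MeOH (10 equiv), CH2Cl2, 25 °C
Reagents that add atoms: methanol CO
Why: Acid-catalysed translactonisation through the methanol hemiacetal, whose hydroxyl attacks the strained bridged lactone carbonyl in a five-membered transition state to give the unstrained 5-methoxy-γ-lactone (pseudo-ester) at C-2 and the free C-4 alcohol; the acetal carbon forms as an epimer mixture that is equilibrated in step 14.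

Step 9
Reactants: 13 4-methoxybenzyl 6-[(5S)-5-hexyl-2-oxo-2,5-dihydrofuran-3-yl]-8-hydroxy-3-methoxy-1-oxo-2-oxaspiro[4.4]nonane-6-carboxylate
Product: 14 4-methoxybenzyl 8-bromo-6-[(5S)-5-hexyl-2-oxo-2,5-dihydrofuran-3-yl]-3-methoxy-1-oxo-2-oxaspiro[4.4]nonane-6-carboxylate (Br β)
Conditions: CBr4, PPh3, 2,6-lutidine, CH2Cl2, 0 → 25 °C
Reagents that add atoms: carbon tetrabromide BrC(Br)(Br)Br
Why: Appel reaction: bromide displaces the alkoxyphosphonium with inversion at the unhindered C-4 flanked by two CH2 groups (the neighbouring carbonyl groups lie on the same face as the leaving group and cannot participate), and the configuration of this centre is later erased in the radical step.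

Step 10
Reactants: 15 2-deoxy-D-ribose
Product: 16 2-deoxy-3,4-O-isopropylidene-D-erythro-pentopyranose
Conditions: 2-methoxypropene, PPTS (cat.), EtOAc, 0 → 25 °C
Reagents that add atoms: 2-methoxypropene COC(C)=C
Why: Acid-catalysed acetonide formation (transacetalisation with the enol ether) engages the cis 3,4-diol of the pyranose form and leaves the lactol free; both sugar centres are carried over unchanged.

Step 11
Reactants: 16 2-deoxy-3,4-O-isopropylidene-D-erythro-pentopyranose
Product: 17 methyl (2Z)-4-[(4S,5R)-5-(hydroxymethyl)-2,2-dimethyl-1,3-dioxolan-4-yl]but-2-enoate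
Conditions: (CF3CH2O)2P(O)CH2CO2Me, KN(SiMe3)2 (2.1 equiv), 18-crown-6, THF, −78 °C; AcOH quench at −78 °C
Reagents that add atoms: methyl bis(2,2,2-trifluoroethyl)phosphonoacetate COC(=O)CP(=O)(OCC(F)(F)F)OCC(F)(F)F
Why: Still–Gennari olefination of the aldehyde form of the lactol: the electron-poor phosphonate gives the Z-enoate under kinetic control at −78 °C, a temperature at which the liberated primary alkoxide should not add to the enoate before the acidic quench.

Step 12
Reactants: 17 methyl (2Z)-4-[(4S,5R)-5-(hydroxymethyl)-2,2-dimethyl-1,3-dioxolan-4-yl]but-2-enoate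
Product: 18 (4S,5S)-5-[(2Z)-4-methoxy-4-oxobut-2-en-1-yl]-2,2-dimethyl-1,3-dioxolane-4-carboxylic acid (cis-dioxolane)
Conditions: TEMPO (20 mol%), PhI(OAc)2 (2.2 equiv), MeCN/H2O 1:1, 25 °C
Reagents that add atoms: water O
Why: TEMPO/PhI(OAc)2 oxidation in aqueous acetonitrile takes the primary alcohol via the aldehyde hydrate to the acid and spares the Z-enoate and the acetonide; the configuration of the new α-centre is immaterial because it becomes a radical in step 13.

Step 13
Reactants: 14 4-methoxybenzyl 8-bromo-6-[(5S)-5-hexyl-2-oxo-2,5-dihydrofuran-3-yl]-3-methoxy-1-oxo-2-oxaspiro[4.4]nonane-6-carboxylate; 18 (4S,5S)-5-[(2Z)-4-methoxy-4-oxobut-2-en-1-yl]-2,2-dimethyl-1,3-dioxolane-4-carboxylic acid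
Product: 19 4-methoxybenzyl 6-[(5S)-5-hexyl-2-oxo-2,5-dihydrofuran-3-yl]-3-methoxy-8-{(4S,5S)-5-[(2Z)-4-methoxy-4-oxobut-2-en-1-yl]-2,2-dimethyl-1,3-dioxolan-4-yl}-1-oxo-2-oxaspiro[4.4]nonane-6-carboxylate (trans-dioxolane; side chain α)
Conditions: 18 (1.5 equiv), Cs2CO3 (0.75 equiv), Ir[dF(CF3)ppy]2(dtbbpy)PF6 (2 mol%), NiCl2·glyme (10 mol%), 4,4′-dimethoxy-2,2′-bipyridine (10 mol%), H2O (20 equiv), MeCN, blue LEDs, 25 °C
Reagents that add atoms: none
Why: The excited iridium photocatalyst oxidises the caesium carboxylate of 18, which loses CO2 to give the dioxolan-4-yl (C-1′) radical, while zerovalent nickel activates the C-4 bromide of 14 by halogen abstraction and rebound; the C-1′ radical is captured at nickel and reductive elimination from the trivalent dialkylnickel forges C-4–C-1′, the reduced photocatalyst returning nickel to its zerovalent state. The closest known reaction type is the metallaphotoredox decarboxylative sp3–sp3 cross-coupling of α-oxy and α-amino acids with primary and secondary alkyl bromides. No ring is closed. At C-1′ the planar radical inside the acetonide bonds on the face anti to the butenoate arm on pyranone C-6, so the erythro sugar centre is rewritten to the trans-dioxolane (the threo diol of the target); at C-4 both configurations of the bromide converge on one alkylnickel, which should form on the α-face because the β-face is screened by the butenolide on C-1 and the lactone CH2 on C-2, and reductive elimination proceeds with retention. The step needs chemoselective decarboxylation (18 holds the only free CO2H, every other carboxyl being an ester or lactone), radical capture by nickel faster than Giese addition to the β-substituted Z-enoate and the α-substituted butenolide (both poor acceptors), and no base-induced epimerisation at the butenolide γ-centre, which is secured by using the carboxylate salt without excess base.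

Step 14
Reactants: 19 4-methoxybenzyl 6-[(5S)-5-hexyl-2-oxo-2,5-dihydrofuran-3-yl]-3-methoxy-8-{(4S,5S)-5-[(2Z)-4-methoxy-4-oxobut-2-en-1-yl]-2,2-dimethyl-1,3-dioxolan-4-yl}-1-oxo-2-oxaspiro[4.4]nonane-6-carboxylate
Product: 21 target, via seco ester 20 (not isolated)
Conditions: CF3CO2H/H2O 9:1, anisole (5 equiv), 0 → 25 °C; then evaporation from PhMe, 40 °C
Reagents that add atoms: water O
Why: Global acidolysis: aqueous CF3CO2H cleaves the PMB ester (cation trapped by anisole), the acetonide and the methyl pseudo-ester, the freed pyranone C-6 hydroxyl then lactonises onto the Z-enoate (six-membered ring, whereas the C-1′ hydroxyl would need a seven-membered one) and the lactol carbon settles in its thermodynamic configuration.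

Compound list
1 | (1S,4S,5S)-3-oxo-2-oxabicyclo[2.2.1]heptane-5-carboxylic acid (acid exo) | [C@H]1(C(=O)O2)C[C@@H]2C[C@@H]1C(=O)O | starting material
2 | (1R,4S,5R)-5-allyl-3-oxo-2-oxabicyclo[2.2.1]heptane-5-carboxylic acid (allyl exo) | [C@H]1(C(=O)O2)C[C@@H]2C[C@]1(C(=O)O)CC=C | intermediate
3 | 1-allyl-4-hydroxy-2-[(4-methoxybenzyloxy)carbonyl]cyclopentane-1-carboxylic acid (CO2H, CO2PMB and OH cis; allyl trans to them) | [C@H]1(C(=O)OCc2ccc(OC)cc2)C[C@@H](O)C[C@]1(C(=O)O)CC=C | intermediate
4 | 4-methoxybenzyl 4-allyl-3-oxo-2-oxabicyclo[2.2.1]heptane-5-carboxylate (ester endo) | [C@H]1(C(=O)OCc2ccc(OC)cc2)C[C@@H]3C[C@]1(C(=O)O3)CC=C | intermediate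
5 | 4-methoxybenzyl 4-allyl-5-(2-methoxy-2-oxoethyl)-3-oxo-2-oxabicyclo[2.2.1]heptane-5-carboxylate (CH2CO2Me exo) | COC(=O)C[C@]1(C(=O)OCc2ccc(OC)cc2)C[C@@H]3C[C@]1(C(=O)O3)CC=C | intermediate
6 | (S)-2-hexyloxirane [(S)-1,2-epoxyoctane] | CCCCCC[C@H]1CO1 | starting material
7 | 4-methoxybenzyl 4-allyl-5-[(4S)-4-hydroxy-1-methoxy-1-oxodecan-2-yl]-3-oxo-2-oxabicyclo[2.2.1]heptane-5-carboxylate (epimers at decanoate C-2) | CCCCCC[C@H](O)CC(C(=O)OC)[C@]1(C(=O)OCc2ccc(OC)cc2)C[C@@H]3C[C@]1(C(=O)O3)CC=C | intermediate (not isolated)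
8 | 4-methoxybenzyl 4-allyl-5-[(5S)-5-hexyl-2-oxotetrahydrofuran-3-yl]-3-oxo-2-oxabicyclo[2.2.1]heptane-5-carboxylate (epimers at furanone C-3) | CCCCCC[C@H]1CC([C@]2(C(=O)OCc3ccc(OC)cc3)C[C@@H]4C[C@]2(C(=O)O4)CC=C)C(=O)O1 | intermediate
9 | 4-methoxybenzyl 4-allyl-5-[(5S)-5-hexyl-2-oxo-3-(phenylselanyl)tetrahydrofuran-3-yl]-3-oxo-2-oxabicyclo[2.2.1]heptane-5-carboxylate | CCCCCC[C@H]1CC([Se]c5ccccc5)([C@]2(C(=O)OCc3ccc(OC)cc3)C[C@@H]4C[C@]2(C(=O)O4)CC=C)C(=O)O1 | intermediate (not isolated)
10 | 4-methoxybenzyl 4-allyl-5-[(5S)-5-hexyl-2-oxo-2,5-dihydrofuran-3-yl]-3-oxo-2-oxabicyclo[2.2.1]heptane-5-carboxylate | CCCCCC[C@H]1C=C([C@]2(C(=O)OCc3ccc(OC)cc3)C[C@@H]4C[C@]2(C(=O)O4)CC=C)C(=O)O1 | intermediate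
11 | 4-methoxybenzyl 5-[(5S)-5-hexyl-2-oxo-2,5-dihydrofuran-3-yl]-3-oxo-4-(2-oxoethyl)-2-oxabicyclo[2.2.1]heptane-5-carboxylate | CCCCCC[C@H]1C=C([C@]2(C(=O)OCc3ccc(OC)cc3)C[C@@H]4C[C@]2(C(=O)O4)CC=O)C(=O)O1 | intermediate
12 | 4-methoxybenzyl 5-[(5S)-5-hexyl-2-oxo-2,5-dihydrofuran-3-yl]-4-(2-hydroxy-2-methoxyethyl)-3-oxo-2-oxabicyclo[2.2.1]heptane-5-carboxylate | CCCCCC[C@H]1C=C([C@]2(C(=O)OCc3ccc(OC)cc3)C[C@@H]4C[C@]2(C(=O)O4)CC(O)OC)C(=O)O1 | intermediate (not isolated)
13 | 4-methoxybenzyl 6-[(5S)-5-hexyl-2-oxo-2,5-dihydrofuran-3-yl]-8-hydroxy-3-methoxy-1-oxo-2-oxaspiro[4.4]nonane-6-carboxylate (OH α; acetal epimers) | CCCCCC[C@H]1C=C([C@]2(C(=O)OCc3ccc(OC)cc3)C[C@@H](O)C[C@]24CC(OC)OC4=O)C(=O)O1 | intermediate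
14 | 4-methoxybenzyl 8-bromo-6-[(5S)-5-hexyl-2-oxo-2,5-dihydrofuran-3-yl]-3-methoxy-1-oxo-2-oxaspiro[4.4]nonane-6-carboxylate (Br β) | CCCCCC[C@H]1C=C([C@]2(C(=O)OCc3ccc(OC)cc3)C[C@H](Br)C[C@]24CC(OC)OC4=O)C(=O)O1 | intermediate
15 | 2-deoxy-D-ribose (drawn as the open-chain aldehyde) | O=CC[C@H](O)[C@H](O)CO | starting material
16 | 2-deoxy-3,4-O-isopropylidene-D-erythro-pentopyranose | OC1C[C@@H]2OC(C)(C)O[C@@H]2CO1 | intermediate
17 | methyl (2Z)-4-[(4S,5R)-5-(hydroxymethyl)-2,2-dimethyl-1,3-dioxolan-4-yl]but-2-enoate | COC(=O)/C=C\C[C@H]1[C@@H](CO)OC(C)(C)O1 | intermediate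
18 | (4S,5S)-5-[(2Z)-4-methoxy-4-oxobut-2-en-1-yl]-2,2-dimethyl-1,3-dioxolane-4-carboxylic acid (cis) | COC(=O)/C=C\C[C@H]1[C@@H](C(=O)O)OC(C)(C)O1 | intermediate
19 | 4-methoxybenzyl 6-[(5S)-5-hexyl-2-oxo-2,5-dihydrofuran-3-yl]-3-methoxy-8-{(4S,5S)-5-[(2Z)-4-methoxy-4-oxobut-2-en-1-yl]-2,2-dimethyl-1,3-dioxolan-4-yl}-1-oxo-2-oxaspiro[4.4]nonane-6-carboxylate (trans-dioxolane) | CCCCCC[C@H]1C=C([C@]2(C(=O)OCc3ccc(OC)cc3)C[C@@H]([C@@H]5OC(C)(C)O[C@H]5C/C=C\C(=O)OC)C[C@]24CC(OC)OC4=O)C(=O)O1 | intermediate
20 | 8-[(1S,2S,4Z)-1,2-dihydroxy-6-methoxy-6-oxohex-4-en-1-yl]-6-[(5S)-5-hexyl-2-oxo-2,5-dihydrofuran-3-yl]-3-hydroxy-1-oxo-2-oxaspiro[4.4]nonane-6-carboxylic acid | CCCCCC[C@H]1C=C([C@]2(C(=O)O)C[C@@H]([C@H](O)[C@@H](O)C/C=C\C(=O)OC)C[C@]24CC(O)OC4=O)C(=O)O1 | intermediate (not isolated)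
21 | target | CCCCCC[C@H]1C=C([C@]2(C(=O)O)C[C@@H]([C@H](O)[C@@H]3CC=CC(=O)O3)C[C@]23C[C@@H](O)OC3=O)C(=O)O1 | target

Total step count: 14. Longest linear sequence: 11 steps (steps 1–9, 13 and 14).

Steps most likely to fail

1. Step 13. What may go wrong: capture of the two secondary radicals at nickel is slow or indiscriminate, so that hydrodebromination of 14, addition of the dioxolanyl radical to the enoate units, or bonding on the β-face of C-4 take over. The fallback sets out from 14 and 18 and comes back at 19, making the same bond by a polar route. Hofer–Moest anodic decarboxylation of 18 in methanol (graphite anode, NaOMe cat., constant current, undivided cell) gives the mixed acetal methyl (2Z)-4-[(4S)-5-methoxy-2,2-dimethyl-1,3-dioxolan-4-yl]but-2-enoate F1. Zn dust with LiCl in THF converts 14 into the cyclopentylzinc bromide F2. Me3SiOTf in CH2Cl2 at −78 °C ionises F1, and the oxocarbenium ion is attacked by F2 anti to the butenoate arm; the configurationally mobile secondary C–Zn bond should react from the less hindered α-face, which gives 19.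

2. Step 6. What may go wrong: the selenium electrophile fails to reach the neopentyl, tertiary enolate carbon, so that 8 is recovered or selenium adds to the allyl alkene. The fallback sets out from 8 and comes back at 10. The same lithium enolate is oxygenated with the small electrophile O2 in the presence of P(OEt)3 to the tertiary α-hydroxy lactone F3. This is dehydrated with the Burgess reagent; as only furanone C-4 carries β-hydrogens, the syn-elimination can only give butenolide 10.

3. Step 1. What may go wrong: the dianion forms sluggishly (endo C–H next to a carboxylate), and the enediolate or the amide base attacks the strained lactone. The fallback sets out from 1 and comes back at 2 by an Ireland–Claisen rearrangement. O-Allylation of 1 (allyl bromide, K2CO3, DMF) gives allyl ester F4. LiN(iPr)2 and Me3SiCl at −78 °C give silyl ketene acetal F5, which rearranges on warming, the allyl group being delivered to the exo face, to the trimethylsilyl ester F6; this is hydrolysed on work-up to 2.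

Further compounds
F1 | step 13 | methyl (2Z)-4-[(4S)-5-methoxy-2,2-dimethyl-1,3-dioxolan-4-yl]but-2-enoate | COC(=O)/C=C\C[C@H]1C(OC)OC(C)(C)O1
F2 | step 13 | 4-methoxybenzyl 8-(bromozincio)-6-[(5S)-5-hexyl-2-oxo-2,5-dihydrofuran-3-yl]-3-methoxy-1-oxo-2-oxaspiro[4.4]nonane-6-carboxylate | CCCCCC[C@H]1C=C([C@]2(C(=O)OCc3ccc(OC)cc3)CC([Zn]Br)C[C@]24CC(OC)OC4=O)C(=O)O1
F3 | step 6 | 4-methoxybenzyl 4-allyl-5-[(5S)-5-hexyl-3-hydroxy-2-oxotetrahydrofuran-3-yl]-3-oxo-2-oxabicyclo[2.2.1]heptane-5-carboxylate | CCCCCC[C@H]1CC(O)([C@]2(C(=O)OCc3ccc(OC)cc3)C[C@@H]4C[C@]2(C(=O)O4)CC=C)C(=O)O1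
F4 | step 1 | allyl (1R,4S,5S)-3-oxo-2-oxabicyclo[2.2.1]heptane-5-carboxylate | [C@H]1(C(=O)O2)C[C@@H]2C[C@@H]1C(=O)OCC=C
F5 | step 1 | (1R,4S)-5-[(allyloxy)(trimethylsilyloxy)methylidene]-2-oxabicyclo[2.2.1]heptan-3-one | [C@H]1(C(=O)O2)C[C@@H]2CC1=C(OCC=C)O[Si](C)(C)C
F6 | step 1 | trimethylsilyl (1R,4S,5R)-5-allyl-3-oxo-2-oxabicyclo[2.2.1]heptane-5-carboxylate | [C@H]1(C(=O)O2)C[C@@H]2C[C@]1(C(=O)O[Si](C)(C)C)CC=C
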